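**Retrosynthetic overview**

- The target is 5,7-dihydroxy-2-henicosyl-4H-chromen-4-one and has no stereocentre. The plan rests on ring A: its oxygens sit on C5, C7 and C8a, each ortho or para to C4a, which carries the C4 carbonyl. All three C–O bonds can therefore come from fluoride displacement on one symmetrical 2,4,6-trifluorobenzoyl unit.
- Late disconnections: the two O-benzyl bonds, then C5–O and C7–O by SNAr of benzyloxide on a 5,7-difluorochromone.
- Key disconnection: O1–C8a (intramolecular SNAr) and C3–C4 (enolate C-aroylation), leading back to 2-tricosanone and 2,4,6-trifluorobenzoyl chloride. The ketone comes from docosanoic acid and CH3Li.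
- Ring order: ring A is bought as the trifluoroarene; ring C is closed in the key step.

Key step: step 2

Remark on the chemistry: the order in which the two fluorides are exchanged, and later the two benzyl groups are cleaved, cannot be fixed in advance. Both monosubstituted intermediates are listed in each case, since each leads to the same product.

**Route**

Step 1
Reactants: 1 docosanoic acid
Product: 4 2-tricosanone, via lithium docosanoate 2 (not isolated), via dilithium tricosane-2,2-diolate 3 (not isolated)
Conditions: CH3Li (2.2 equiv, Et2O solution), THF, 0 °C → rt; inverse quench into cold 1 M HCl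
Reagents that add atoms: methyllithium, [Li]C
Why: Organolithium addition to a lithium carboxylate: the first equivalent forms carboxylate 2 and the second adds to give the gem-diolate 3, which does not collapse before protonation, so the ketone should appear only when the excess CH3Li is destroyed in the acidic quench.

Step 2
Reactants: 4 2-tricosanone; 5 2,4,6-trifluorobenzoyl chloride
Product: 9 5,7-difluoro-2-henicosyl-4H-chromen-4-one, via lithium tricos-1-en-2-olate 6 (not isolated), via trifluorophenyl 1,3-diketone 7 (not isolated), via lithium diketonate 8 (not isolated)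
Conditions: LiN(SiMe3)2 (2.2 equiv), THF, −40 °C, slow addition of 4 in THF; 5 (0.95 equiv), −40 → 0 °C; then DMPU, 65 °C; aq. NH4Cl
Reagents that add atoms: none
Why: Slow addition of 4 to an excess of LiN(SiMe3)2 should remove a proton from the C1 methyl group under kinetic control, and enolate 6 should attack the acid chloride through carbon (Claisen-type C-aroylation) to give diketone 7, which the remaining base converts at once into the chelated diketonate 8; this also suppresses a second aroylation while 5 is the limiting reagent. On warming with DMPU, which loosens the lithium chelate, the oxygen on the alkyl-side carbon of 8 should add to an ortho C–F carbon to give a Meisenheimer complex stabilized by the adjacent carbonyl and the two remaining fluorines, and loss of fluoride forms the O1–C8a bond. The closest known reaction type is the base-mediated intramolecular SNAr of 1-(2-fluoroaryl)-1,3-diketones to chromones, run here in the same flask as the enolate aroylation that forms C3–C4. Ring C closes in a 6-exo-trig addition–elimination at the aromatic carbon. No stereocentre is formed. The step needs methyl over methylene enolization, secured by the hindered base, the low temperature and the absence of free ketone, and C- over O-acylation, favoured by the lithium counter-ion; the two ortho fluorines are equivalent by the symmetry of the ring and attack through carbon would need a four-membered ring, so a single chromone should result.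

Step 3
Reactants: 9 5,7-difluoro-2-henicosyl-4H-chromen-4-one
Product: 12 5,7-bis(benzyloxy)-2-henicosyl-4H-chromen-4-one, via 7-benzyloxy-5-fluoro monoether 10 (not isolated), via 5-benzyloxy-7-fluoro monoether 11 (not isolated)
Conditions: PhCH2OH (4 equiv), NaH (3 equiv), THF, 0 °C → rt; then 9, DMSO added, rt → 60 °C
Reagents that add atoms: benzyl alcohol, OCc1ccccc1
Why: Double nucleophilic aromatic substitution (SNAr, addition–elimination) by benzyloxide should proceed because C7 is para and C5 ortho to the C4 carbonyl on C4a, so each Meisenheimer complex is stabilized by that carbonyl, while the excess of benzyl alcohol keeps the base as the alkoxide and the dry medium lets any addition at C2 revert; either monoether leads to the same bis-ether.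

Step 4
Reactants: 12 5,7-bis(benzyloxy)-2-henicosyl-4H-chromen-4-one
Product: 15 5,7-dihydroxy-2-henicosyl-4H-chromen-4-one, via 7-benzyloxy-5-hydroxy chromone 13 (not isolated), via 5-benzyloxy-7-hydroxy chromone 14 (not isolated)
Conditions: H2 (1 atm), 10% Pd/C, THF/EtOAc, rt
Reagents that add atoms: none
Why: Heterogeneous hydrogenolysis of the two aryl benzyl ethers should be much faster than reduction of the electron-rich C2=C3 bond of the vinylogous ester, so stopping after uptake of two equivalents of H2 should give the diphenol.

**Compound list**

1 | docosanoic acid | CCCCCCCCCCCCCCCCCCCCCC(=O)O | starting material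
2 | lithium docosanoate | [Li+].CCCCCCCCCCCCCCCCCCCCCC(=O)[O-] | intermediate
3 | dilithium tricosane-2,2-diolate | [Li+].[Li+].CCCCCCCCCCCCCCCCCCCCCC(C)([O-])[O-] | intermediate
4 | 2-tricosanone | CCCCCCCCCCCCCCCCCCCCCC(C)=O | intermediate
5 | 2,4,6-trifluorobenzoyl chloride | O=C(Cl)c1c(F)cc(F)cc1F | starting material
6 | lithium tricos-1-en-2-olate | [Li+].CCCCCCCCCCCCCCCCCCCCCC(=C)[O-] | intermediate
7 | 1-(2,4,6-trifluorophenyl)tetracosane-1,3-dione | CCCCCCCCCCCCCCCCCCCCCC(=O)CC(=O)c1c(F)cc(F)cc1F | intermediate
8 | lithium (Z)-1-oxo-1-(2,4,6-trifluorophenyl)tetracos-2-en-3-olate | [Li+].CCCCCCCCCCCCCCCCCCCCC/C([O-])=C/C(=O)c1c(F)cc(F)cc1F | intermediate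
9 | 5,7-difluoro-2-henicosyl-4H-chromen-4-one | CCCCCCCCCCCCCCCCCCCCCc1cc(=O)c2c(F)cc(F)cc2o1 | intermediate
10 | 7-(benzyloxy)-5-fluoro-2-henicosyl-4H-chromen-4-one | CCCCCCCCCCCCCCCCCCCCCc1cc(=O)c2c(F)cc(OCc3ccccc3)cc2o1 | intermediate
11 | 5-(benzyloxy)-7-fluoro-2-henicosyl-4H-chromen-4-one | CCCCCCCCCCCCCCCCCCCCCc1cc(=O)c2c(OCc3ccccc3)cc(F)cc2o1 | intermediate
12 | 5,7-bis(benzyloxy)-2-henicosyl-4H-chromen-4-one | CCCCCCCCCCCCCCCCCCCCCc1cc(=O)c2c(OCc3ccccc3)cc(OCc3ccccc3)cc2o1 | intermediate
13 | 7-(benzyloxy)-5-hydroxy-2-henicosyl-4H-chromen-4-one | CCCCCCCCCCCCCCCCCCCCCc1cc(=O)c2c(O)cc(OCc3ccccc3)cc2o1 | intermediate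
14 | 5-(benzyloxy)-7-hydroxy-2-henicosyl-4H-chromen-4-one | CCCCCCCCCCCCCCCCCCCCCc1cc(=O)c2c(OCc3ccccc3)cc(O)cc2o1 | intermediate
15 | 5,7-dihydroxy-2-henicosyl-4H-chromen-4-one | CCCCCCCCCCCCCCCCCCCCCc1cc(=O)c2c(O)cc(O)cc2o1 | target

**Totals**

Total step count: 4. Longest linear sequence: 4 steps (1 → 4 → 9 → 12 → 15).

**Steps most likely to fail**

Step 2. What may go wrong: proton removal on the C3 methylene side of 4, acylation of enolate 6 at oxygen, or a second aroylation of 8; each diverts material into isomeric or over-acylated products. The fallback builds the 1,3-dicarbonyl unit with reversed polarity, so that C2–C3 is formed in place of C3–C4 and the ketone to be enolized has a single α-carbon. It sets out from docosanoic acid 1, which SOCl2 (cat. DMF, toluene, 70 °C) should convert into docosanoyl chloride F1. Commercial 2',4',6'-trifluoroacetophenone (CC(=O)c1c(F)cc(F)cc1F) is deprotonated with LiN(SiMe3)2 (2.1 equiv, THF, −78 °C) to lithium 1-(2,4,6-trifluorophenyl)ethen-1-olate F2. Addition of F1 should give, by C-acylation, the diketone 7, at which the fallback comes back to the route; deprotonation to 8 and ring closure to 9 then follow as in step 2.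

Step 3. What may go wrong: the exchange stalling after the first ether, because the new alkoxy group deactivates ring A, and opening of ring C by benzyloxide addition at C2, followed by cleavage of the resulting diketone if traces of hydroxide are present. The fallback places the benzyloxy groups on ring A before ring C exists (Baker–Venkataraman route), so no fluoride exchange is needed. It sets out from docosanoic acid 1, which is esterified (DCC, DMAP, CH2Cl2) with commercial 1-[2,4-bis(benzyloxy)-6-hydroxyphenyl]ethanone (CC(=O)c1c(O)cc(OCc2ccccc2)cc1OCc1ccccc1) to give 2-acetyl-3,5-bis(benzyloxy)phenyl docosanoate F3. KOC(CH3)3 in THF should bring about the O-to-C acyl shift to 1-[2,4-bis(benzyloxy)-6-hydroxyphenyl]tetracosane-1,3-dione F4 after acidic work-up. Cyclodehydration (cat. TsOH, toluene, 80 °C) should then give 12, where the fallback rejoins the route.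

Step 1. What may go wrong: incomplete addition to the sparingly soluble lithium carboxylate 2, and a further addition of CH3Li to ketone released too early, leading to the tertiary alcohol. The fallback uses an acyl donor that can add only one methyl group. It sets out from docosanoic acid 1, which 1,1'-carbonyldiimidazole (THF, rt) should convert into 1-(1H-imidazol-1-yl)docosan-1-one F5. N,O-Dimethylhydroxylamine hydrochloride then gives N-methoxy-N-methyldocosanamide F6. CH3MgBr (THF, 0 °C) should add once to give the chelated bromomagnesium 2-[methoxy(methyl)amino]tricosan-2-olate F7, which on work-up with aqueous HCl releases 2-tricosanone 4, where the fallback comes back to the route.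

**Further compounds**

F1 | step 2 | docosanoyl chloride | CCCCCCCCCCCCCCCCCCCCCC(=O)Cl
F2 | step 2 | lithium 1-(2,4,6-trifluorophenyl)ethen-1-olate | [Li+].C=C([O-])c1c(F)cc(F)cc1F
F3 | step 3 | 2-acetyl-3,5-bis(benzyloxy)phenyl docosanoate | CCCCCCCCCCCCCCCCCCCCCC(=O)Oc1cc(OCc2ccccc2)cc(OCc2ccccc2)c1C(C)=O
F4 | step 3 | 1-[2,4-bis(benzyloxy)-6-hydroxyphenyl]tetracosane-1,3-dione | CCCCCCCCCCCCCCCCCCCCCC(=O)CC(=O)c1c(O)cc(OCc2ccccc2)cc1OCc1ccccc1
F5 | step 1 | 1-(1H-imidazol-1-yl)docosan-1-one | CCCCCCCCCCCCCCCCCCCCCC(=O)n1ccnc1
F6 | step 1 | N-methoxy-N-methyldocosanamide | CCCCCCCCCCCCCCCCCCCCCC(=O)N(C)OC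
F7 | step 1 | bromomagnesium 2-[methoxy(methyl)amino]tricosan-2-olate | CCCCCCCCCCCCCCCCCCCCCC(C)(O[Mg]Br)N(C)OC
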